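**Retrosynthetic overview**
- Target 10 comes from the cis-ketone 9 by axial hydride delivery, and 9 from the (S)-2,3-dihydro-4H-pyran-4-one 8 by face-selective hydrogenation.
- 8 comes from the acyclic enedione 7 by a catalytic enantioselective 6-endo oxa-Michael ring closure. This forms the C2–O1 bond and sets the absolute configuration.
- 7 comes from dione 3 and syringaldehyde 4 by boron-templated aldol condensation; 3 comes from zingerone 1 and ethyl acetate 2 by Claisen condensation.
- Both arenes are bought; the oxane ring is the only ring formed (step 3). Phenols stay unprotected throughout.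

Assumption: the SMILES encodes the all-cis (2S,4R,6S) oxan-4-ol. Of the quinidine- and quinine-derived catalysts, the one that gives (S)-8 is used in step 3; the sense of induction is to be established on the first run.

**Step 1**
Reactants: 1 zingerone [4-(4-hydroxy-3-methoxyphenyl)butan-2-one]; 2 ethyl acetate
Product: 3 6-(4-hydroxy-3-methoxyphenyl)hexane-2,4-dione
Conditions: NaH (3.5 equiv), EtOAc (4 equiv), THF, slow addition of 1, reflux; then 1 M HCl
Reagents that add atoms: none
Why: Crossed Claisen condensation in which the ketone enolate is acetylated by the ester and the reversible process drains to the methyl-acylated linear β-diketone, because only that isomer gives the unhindered stable diketonate, while the phenol rides along as its sodium phenoxide.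

**Step 2**
Reactants: 3 6-(4-hydroxy-3-methoxyphenyl)hexane-2,4-dione; 4 syringaldehyde (4-hydroxy-3,5-dimethoxybenzaldehyde)
Product: 7 (E)-1-(4-hydroxy-3,5-dimethoxyphenyl)-7-(4-hydroxy-3-methoxyphenyl)hept-1-ene-3,5-dione, via dione dibutoxyboron chelate 5 (not isolated), via enedione dibutoxyboron chelate 6 (not isolated)
Conditions: B2O3 (0.7 equiv), EtOAc, 80 °C; then 4, B(OnBu)3 (2 equiv), n-BuNH2 (0.4 equiv), 80 °C; then 0.4 M HCl, 60 °C
Reagents that add atoms: tributyl borate, CCCCOB(OCCCC)OCCCC (its boron and two butoxy groups are carried only by 5 and 6 and are lost again on hydrolysis)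
Why: Pabon-type boron-templated aldol condensation in which O,O-chelation blocks the central carbon against Knoevenagel reaction and activates the terminal methyl, which condenses with the aldehyde under amine catalysis to the thermodynamic (E)-enone before dilute acid releases the diketone, free phenols being tolerated as in curcuminoid syntheses.

**Step 3**
Reactants: 7 (E)-1-(4-hydroxy-3,5-dimethoxyphenyl)-7-(4-hydroxy-3-methoxyphenyl)hept-1-ene-3,5-dione
Product: 8 (S)-2-(4-hydroxy-3,5-dimethoxyphenyl)-6-[2-(4-hydroxy-3-methoxyphenyl)ethyl]-2,3-dihydro-4H-pyran-4-one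
Conditions: N-[3,5-bis(trifluoromethyl)phenyl]squaramide of 9-amino-9-deoxy-epi-quinidine or 9-amino-9-deoxy-epi-quinine (10 mol%, pseudoenantiomer giving the drawn configuration), CH2Cl2/PhMe (1:1), 0 °C, 48 h; silica plug at full conversion
Reagents that add atoms: none
Why: Proposed new method: enantioselective 6-endo-trig oxa-Michael ring closure of an acyclic β-diketone enol onto its own β-aryl enone arm under bifunctional base/hydrogen-bond-donor catalysis — the quinuclidine nitrogen deprotonates the diketone (the most acidic site, well below the phenols), the resulting ammonium dienolate can leave the chelated U-shape, the squaramide N–H pair binds and activates the enone carbonyl and holds the C5 dienolate oxygen over one enantiotopic face of C1, and C–O bond formation followed by C-protonation from the ammonium releases (S)-8 and the free base, attack through carbon being excluded (four-membered ring) and the product, which has lost the acidic diketone proton, being reopened only slowly by the weak base at 0 °C so that the kinetic ee should hold; the closest known reaction types are the racemic acid-mediated cyclisation of α,β-unsaturated 1,3-diketones to 2,3-dihydro-4H-pyran-4-ones (cyclocurcumin formation) and the bifunctional amine–thiourea asymmetric oxa-Michael cyclisation of activated 2′-hydroxychalcones to flavanones.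

**Step 4**
Reactants: 8 (S)-2-(4-hydroxy-3,5-dimethoxyphenyl)-6-[2-(4-hydroxy-3-methoxyphenyl)ethyl]-2,3-dihydro-4H-pyran-4-one
Product: 10 (2S,4R,6S)-2-(4-hydroxy-3,5-dimethoxyphenyl)-6-[2-(4-hydroxy-3-methoxyphenyl)ethyl]oxan-4-ol, via cis-oxan-4-one 9 (not isolated)
Conditions: H2 (1 atm), 10% Pd/C, THF/MeOH (4:1), rt, stop at H2 uptake of 1 equiv; filter (Celite); then NaBH4 (1.5 equiv), −20 → 0 °C; aq. NH4Cl
Reagents that add atoms: none
Why: Heterogeneous hydrogenation delivers H2 to the ring enol-ether alkene from the face opposite the C2 aryl group to give the 2,6-cis (2S,6S) ketone, and borohydride reduction of this diequatorial, conformationally locked oxan-4-one proceeds by axial attack to the equatorial (4R) alcohol, which is the all-cis target.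

**Compound list**
1 | zingerone, 4-(4-hydroxy-3-methoxyphenyl)butan-2-one | CC(=O)CCc1ccc(O)c(OC)c1 | starting material
2 | ethyl acetate | CCOC(C)=O | starting material
3 | 6-(4-hydroxy-3-methoxyphenyl)hexane-2,4-dione | CC(=O)CC(=O)CCc1ccc(O)c(OC)c1 | intermediate
4 | syringaldehyde, 4-hydroxy-3,5-dimethoxybenzaldehyde | COc1cc(C=O)cc(OC)c1O | starting material
5 | dibutoxyboron O,O′-chelate of dione 3 (drawn as the monomeric 1:1 chelate) | CCCCO[B-]1(OCCCC)OC(C)=CC(CCc2ccc(O)c(OC)c2)=[O+]1 | intermediate
6 | dibutoxyboron O,O′-chelate of enedione 7, (E)-alkene | CCCCO[B-]1(OCCCC)OC(/C=C/c2cc(OC)c(O)c(OC)c2)=CC(CCc2ccc(O)c(OC)c2)=[O+]1 | intermediate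
7 | (E)-1-(4-hydroxy-3,5-dimethoxyphenyl)-7-(4-hydroxy-3-methoxyphenyl)hept-1-ene-3,5-dione | COc1cc(/C=C/C(=O)CC(=O)CCc2ccc(O)c(OC)c2)cc(OC)c1O | intermediate
8 | (S)-2-(4-hydroxy-3,5-dimethoxyphenyl)-6-[2-(4-hydroxy-3-methoxyphenyl)ethyl]-2,3-dihydro-4H-pyran-4-one | COc1cc(CCC2=CC(=O)C[C@@H](c3cc(OC)c(O)c(OC)c3)O2)ccc1O | intermediate
9 | (2S,6S)-2-(4-hydroxy-3,5-dimethoxyphenyl)-6-[2-(4-hydroxy-3-methoxyphenyl)ethyl]oxan-4-one (2,6-cis) | COc1cc(CC[C@H]2CC(=O)C[C@@H](c3cc(OC)c(O)c(OC)c3)O2)ccc1O | intermediate
10 | (2S,4R,6S)-2-(4-hydroxy-3,5-dimethoxyphenyl)-6-[2-(4-hydroxy-3-methoxyphenyl)ethyl]oxan-4-ol (all-cis) | COc1cc(CC[C@H]2C[C@@H](O)C[C@@H](c3cc(OC)c(O)c(OC)c3)O2)ccc1O | target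

**Totals**
Total step count: 4. Longest linear sequence: 4 (1 → 3 → 7 → 8 → 10).

**Three steps most likely to fail**

Step 3 (the proposed new ring closure). The β-aryl enone is electron-rich and therefore a slow acceptor. The closure is also reversible, so ee could erode by retro-oxa-Michael reaction or through a quinone methide from the 4-hydroxyaryl group. The fallback sets out from 7 and comes back at 8. It uses the known acid-mediated 6-endo cyclisation of α,β-unsaturated 1,3-diketones (CF3CO2H, toluene, 60 °C) to give racemic 2-(4-hydroxy-3,5-dimethoxyphenyl)-6-[2-(4-hydroxy-3-methoxyphenyl)ethyl]-2,3-dihydro-4H-pyran-4-one F4. Preparative chiral SFC on an amylose tris(3,5-dimethylphenylcarbamate) phase then gives 8, so the stereocentre comes from separation and not from catalysis.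

Step 1 (Claisen condensation on a free phenol). Risks are self-aldol of zingerone, acylation at the methylene, and a poorly soluble phenoxide. The fallback sets out from 1 and comes back at 3, replacing equilibrium acylation by a kinetic aldol/oxidation sequence of the kind used for gingerols. Silylation (TBSCl, imidazole, DMF) gives 4-[4-(tert-butyldimethylsilyloxy)-3-methoxyphenyl]butan-2-one F1. The kinetic methyl-side enolate (LiN(iPr)2, THF, −78 °C) is added to acetaldehyde to give racemic 1-[4-(tert-butyldimethylsilyloxy)-3-methoxyphenyl]-5-hydroxyhexan-3-one F2. Oxidation with 2-iodoxybenzoic acid (EtOAc, 77 °C) gives 6-[4-(tert-butyldimethylsilyloxy)-3-methoxyphenyl]hexane-2,4-dione F3. Desilylation (Bu4NF, AcOH, THF, 0 °C) returns 3.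

Step 4 (hydrogenation part). The 2-(4-hydroxyaryl) benzylic C–O bond may be hydrogenolysed, or the ketone over-reduced, on Pd/C. The fallback sets out from 8 and comes back at 9. It replaces surface hydrogenation by ionic conjugate reduction with LiBH(sBu)3 (3.5 equiv, the first two consumed by the phenols; THF, −78 °C; aq. NH4Cl). Axial hydride attack at C6 gives the same 2,6-cis ketone 9, which is then reduced with NaBH4 as in step 4. This detour makes no new compound: none F0.

**Further compounds**
F1 | step 1 | 4-[4-(tert-butyldimethylsilyloxy)-3-methoxyphenyl]butan-2-one | CC(=O)CCc1ccc(O[Si](C)(C)C(C)(C)C)c(OC)c1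
F2 | step 1 | rac-1-[4-(tert-butyldimethylsilyloxy)-3-methoxyphenyl]-5-hydroxyhexan-3-one | CC(O)CC(=O)CCc1ccc(O[Si](C)(C)C(C)(C)C)c(OC)c1
F3 | step 1 | 6-[4-(tert-butyldimethylsilyloxy)-3-methoxyphenyl]hexane-2,4-dione | CC(=O)CC(=O)CCc1ccc(O[Si](C)(C)C(C)(C)C)c(OC)c1
F4 | step 3 | rac-2-(4-hydroxy-3,5-dimethoxyphenyl)-6-[2-(4-hydroxy-3-methoxyphenyl)ethyl]-2,3-dihydro-4H-pyran-4-one | COc1cc(CCC2=CC(=O)CC(c3cc(OC)c(O)c(OC)c3)O2)ccc1O
F0 | step 4 | none | none
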